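We have no constants for this flask yet, only readings from the earlier runs.

| flask | starting material | partner | time |
|---|---|---|---|
| spring | 300 mM | 300 mM |  |
| autumn | 900 mM | 300 mM |  |
| summer | 300 mM | 900 mM |  |
| winter | 180 mM | 180 mM | 5.3 min |

| spring run: time / min | spring run: [product] / mM | autumn run: time / min | autumn run: [product] / mM | summer run: time / min | summer run: [product] / mM |
|---|---|---|---|---|---|
| 0.19 | 9.7 | 0.19 | 33.8 | 0.19 | 20.8 |
| 0.58 | 35.4 | 0.58 | 94.3 | 0.58 | 58.9 |
| 1.1 | 57.9 | 1.1 | 155.0 | 1.1 | 100.7 |
| 1.7 | 83.1 | 1.7 | 207.0 | 1.7 | 137.6 |
| 2.5 | 111.1 | 2.5 | 248.8 | 2.5 | 175.0 |
| 3.3 | 129.5 | 3.3 | 272.5 | 3.3 | 204.8 |
| 4.3 | 151.9 | 4.3 | 282.0 | 4.3 | 228.8 |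
| 5.3 | 168.0 | 5.3 | 284.0 | 5.3 | 246.3 |

(readings scatter by 0.9 mM)

- Overall: starting material + partner -> product.
- Constant volume, constant temperature.
- A reading of a species includes what of it is bound.
- "The second partner" is partner.
- An order is taken over about fifteen percent of the charge, up and down.

- the exponent of [partner] in the starting rate at the charge of the spring run (at the point where two percent of the starting material have become product)
- the exponent of [starting material] in the starting rate at the charge of the spring run (at the point where two percent of the starting material have become product) (one fixed amount of product, the same in the runs compared)
- product in the winter run at 5.3 min, as a share of the starting material charged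

The winter flask holds equal charges of starting material and partner; our rule below is made for equal charges, so leave them equal. Between the spring and summer runs, tripling the partner raises the product read at 0.58 min from 35.4 mM to 58.9 mM. That gives a rough partner exponent of 0.463, about half. Tripling the starting material, from the spring to the autumn run, multiplies the product read at that time by 2.66, so its exponent is near one. We read this as partner pairing with itself and reacting through a free part that grows slowly with the charge.

With equal charges, the time to turn a given share then scales as the charge to the power of minus that exponent. The spring run read 151.9 mM at 4.3 min, about half of its starting material. The winter half-time, that spring time stretched by the charge ratio raised to the partner exponent, is 5.45 min. The asked 5.3 min falls short of it, so, scaling the spring share in proportion to the time, we expect product in the winter run at 49.3%, just under half of the starting material.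

The forecast gives 0.62 for partner, 0.97 for starting material and 45% for winter, a lower share than ours: “The local order at 300 mM is then about 0.6.”

The simulation gives 0.58, 1.0 and 47.5%.

    starting material + partner → product + by-product (3.234 M⁻¹ min⁻¹)
    2 partner ⇌ idle reagent dimer, settled at all times (26.80 M⁻¹)
    2 partner → lost reagent (1.464 M⁻¹ min⁻¹)

Our winter half-time of 5.45 min lies 0.150 min past the asked time, and at the asked time the winter run stands just under half. The partner exponent comes from the idle reagent dimer: with that pairing removed, it is 1.0 rather than 0.58. The same pairing holds back the winter run, which without it gives 57.6% rather than 47.5%.

Readings and results were generated by integration with constants of no real substance, and the scatter is random.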